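**Plan**

- Numbering: ring B is the cyclohexane that keeps the free CO2H (C1 quaternary, C3 carries a caffeoyl ester, O4 and O5 free). Ring A is the acyl-donor ring (C1′ to C6′, caffeoyl on O5′).
- Retrosynthesis: protecting groups and both caffeoyl esters come off first. Ring A is then cut at C1′–C2′ and C4′–C5′, back to a 4,4-diethoxy-2-oxobutanoate ester on O1 of ring B, so the hindered inter-ring ester is only ever made from oxalyl chloride. Ring B is cut the same way at C1–C2 and C4–C5, to tert-butyl 4,4-diethoxy-2-oxobutanoate and silyl-protected hydroxyacetone.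
- Enabling feature: in each ring the C3 oxygen lies between C2H2 and C4H(O), and the carbinol carbons C1 and C5 are both β to C3. Each ring is therefore a 1,5-dihydroxy-3-oxocyclohexane (double aldol) retron.
- Forward order: ring B annulation in one flask (C2 to C1 aldol, then release of the C5 aldehyde and C4 to C5 aldol), O5 silylation, C3 reduction, O3 acylation, oxalylation and homologation at O1, ring A annulation, O5′ acylation, C3′ reduction, one acid deprotection.
- Stereochemistry: C1 and C1′ come from the copper bis(oxazoline) catalyst. C4/C5 and C4′/C5′ follow from C1/C1′ in the all-equatorial ring closure. C3 and C3′ come from chelation-controlled ketone reduction. The C3 ketone also distinguishes O3 from O5 in each ring.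

Key step: step 3

Assumption: the (S,S)-bis(oxazoline) copper catalyst is taken to attack the si face of 2-oxo esters that carry a CH2 substituent, as it does with pyruvates; this gives the series required here, in which both rings are enantiomeric to the quinate of natural (−)-quinic acid.

(S,S)-t-Bu-box = (4S,4′S)-2,2′-(propane-2,2-diyl)bis(4-tert-butyl-4,5-dihydro-1,3-oxazole).

**Step 1**
Reactants: 1 tert-butyl chlorooxoacetate; 2 ethyl vinyl ether
Product: 4 tert-butyl 4,4-diethoxy-2-oxobutanoate, via chloro ether 3 (not isolated)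
Conditions: CH2Cl2, −30 to 0 °C; then EtOH, pyridine, 0 °C to rt
Reagents that add atoms: ethanol (CCO)
Why: The acyl chloride acylates the electron-rich vinyl ether at carbon (acylation of an enol ether) to give the α-chloro ether 3, which ethanol substitutes through the oxocarbenium ion while pyridine takes up HCl, so the future C5 aldehyde arrives masked as a diethyl acetal and no stereocenter is formed.

**Step 2**
Reactants: 5 1-[(tert-butyldimethylsilyl)oxy]propan-2-one
Product: 7 tert-butyldimethyl({2-[(trimethylsilyl)oxy]prop-2-en-1-yl}oxy)silane, via lithium enolate 6 (not isolated)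
Conditions: LiN(i-Pr)2, THF, −78 °C; then Me3SiCl, −78 to 0 °C
Reagents that add atoms: chlorotrimethylsilane (C[Si](C)(C)Cl)
Why: Kinetic deprotonation by the hindered lithium amide should remove a methyl proton, because the bulky non-chelating silyl ether shields the CH2O side, and O-silylation then fixes the terminal enol silane (regioselective silyl enol ether formation) without creating a stereocenter.

**Step 3**
Reactants: 7 tert-butyldimethyl({2-[(trimethylsilyl)oxy]prop-2-en-1-yl}oxy)silane; 4 tert-butyl 4,4-diethoxy-2-oxobutanoate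
Product: 10 tert-butyl (1S,4R,5S)-4-[(tert-butyldimethylsilyl)oxy]-1,5-dihydroxy-3-oxocyclohexane-1-carboxylate, via silyl aldol adduct 8 (not isolated), via keto aldehyde 9 (not isolated)
Conditions: Cu(OTf)2 (10 mol%), (S,S)-t-Bu-box (11 mol%), THF, −78 °C; then H2O, CF3CO2H (0.5 equiv), proline (0.5 equiv, the enantiomer matched to 9), DMSO, 0 °C to rt
Reagents that add atoms: water (O)
Why: The divalent copper bis(oxazoline) Lewis acid binds the 1,2-dicarbonyl unit of 4 as a five-membered chelate and the terminal enol silane 7 adds to the keto carbon (Mukaiyama aldol), forming C1–C2 and giving silyl ether 8; aqueous acid with proline then cleaves the trimethylsilyl ether and the acetal to keto aldehyde 9, whose C3 ketone reacts as the enamine towards C4 and closes onto the C5 aldehyde, forming C4–C5. The closest known reaction types are the copper bis(oxazoline)-catalysed Mukaiyama aldol of enol silanes with pyruvate esters and the proline-catalysed Hajos–Parrish-type ketol cyclization, which stops at the β-hydroxy ketone. Ring B is closed in a 6-(enolendo)-exo-trig mode. C1 is set by the catalyst, whose (S,S)-ligand leaves the si face of the chelated keto group open; C4 and C5 are set from C1 through a chair transition state that places the tert-butyl ester, the silyloxy group and the new hydroxyl equatorial, which is also the most stable isomer and the one to which the enolisable C4 can converge. The step needs regioselectivity (C2 and not C4 must attack the keto ester, and C1 must react before C5), which the pre-formed terminal enol silane and the acetal mask on C5 during the Lewis acid stage should secure. Only closure through C4 is productive, since closure through C2 would give a four-membered ring.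

**Step 4**
Reactants: 10 tert-butyl (1S,4R,5S)-4-[(tert-butyldimethylsilyl)oxy]-1,5-dihydroxy-3-oxocyclohexane-1-carboxylate
Product: 11 tert-butyl (1S,4R,5S)-4,5-bis[(tert-butyldimethylsilyl)oxy]-1-hydroxy-3-oxocyclohexane-1-carboxylate
Conditions: t-BuMe2SiCl, imidazole, DMF, 0 °C to rt
Reagents that add atoms: tert-butyldimethylsilyl chloride (CC(C)(C)[Si](C)(C)Cl)
Why: Silyl ether formation should take the secondary equatorial C5 hydroxyl in preference to the tertiary C1 hydroxyl on steric grounds, while the C3 ketone keeps O3 distinct from O5 and no stereocenter is touched.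

**Step 5**
Reactants: 11 tert-butyl (1S,4R,5S)-4,5-bis[(tert-butyldimethylsilyl)oxy]-1-hydroxy-3-oxocyclohexane-1-carboxylate
Product: 12 tert-butyl (1R,3S,4S,5S)-4,5-bis[(tert-butyldimethylsilyl)oxy]-1,3-dihydroxycyclohexane-1-carboxylate
Conditions: Et2BOMe, THF/MeOH (4:1), −78 °C; then NaBH4, −78 °C; AcOH, MeOH co-evaporation
Reagents that add atoms: none
Why: In this Narasaka–Prasad reduction the boron additive holds the axial C1 oxygen and the C3 carbonyl oxygen in a chelate, so external hydride should enter from the equatorial direction and give the axial C3 hydroxyl, cis to O1 and O4 as the target requires.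

**Step 6**
Reactants: 13 3,4-dihydroxybenzaldehyde
Product: 14 2,2-dimethyl-1,3-benzodioxole-5-carbaldehyde
Conditions: 2,2-dimethoxypropane, TsOH·H2O (cat.), toluene, reflux with removal of MeOH
Reagents that add atoms: 2,2-dimethoxypropane (COC(C)(C)OC)
Why: Acid-catalysed ketal exchange with the catechol, driven by removal of methanol, gives the isopropylidene ketal, which the final acid step removes together with all other protecting groups.

**Step 7**
Reactants: 14 2,2-dimethyl-1,3-benzodioxole-5-carbaldehyde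
Product: 16 (2E)-3-(2,2-dimethyl-1,3-benzodioxol-5-yl)prop-2-enoic acid, via arylidenemalonic acid 15 (not isolated)
Conditions: malonic acid, pyridine, piperidine (cat.), 90 °C
Reagents that add atoms: malonic acid (OC(=O)CC(=O)O)
Why: Knoevenagel–Doebner condensation followed by decarboxylation of the arylidenemalonic acid should give the cinnamic acid as the thermodynamically favoured E isomer.

**Step 8**
Reactants: 12 tert-butyl (1R,3S,4S,5S)-4,5-bis[(tert-butyldimethylsilyl)oxy]-1,3-dihydroxycyclohexane-1-carboxylate; 16 (2E)-3-(2,2-dimethyl-1,3-benzodioxol-5-yl)prop-2-enoic acid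
Product: 17 tert-butyl (1R,3S,4S,5S)-4,5-bis[(tert-butyldimethylsilyl)oxy]-3-{[(2E)-3-(2,2-dimethyl-1,3-benzodioxol-5-yl)prop-2-enoyl]oxy}-1-hydroxycyclohexane-1-carboxylate
Conditions: DCC, DMAP (cat.), CH2Cl2, 0 °C to rt
Reagents that add atoms: none
Why: Steglich esterification through the acylpyridinium ion should acylate the only secondary hydroxyl, the axial O3, and leave the tertiary C1 hydroxyl and all stereocenters untouched.

**Step 9**
Reactants: 17 tert-butyl (1R,3S,4S,5S)-4,5-bis[(tert-butyldimethylsilyl)oxy]-3-{[(2E)-3-(2,2-dimethyl-1,3-benzodioxol-5-yl)prop-2-enoyl]oxy}-1-hydroxycyclohexane-1-carboxylate; 2 ethyl vinyl ether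
Product: 20 4,4-diethoxy-2-oxobutanoate of the C1 hydroxyl of 17, via chlorooxoacetate 18 (not isolated), via chloro ether 19 (not isolated)
Conditions: (COCl)2 (3 equiv), pyridine, CH2Cl2, 0 °C to rt, then evaporation of excess (COCl)2; ethyl vinyl ether, CH2Cl2, 0 °C to rt; then EtOH, pyridine, 0 °C to rt
Reagents that add atoms: oxalyl chloride (ClC(=O)C(=O)Cl); ethanol (CCO)
Why: The small and very electrophilic oxalyl chloride should acylate the hindered tertiary C1 hydroxyl where a bulky acid could not (alcohol acylation to an alkyl chlorooxoacetate), after which the remaining acyl chloride acylates ethyl vinyl ether and ethanol converts chloro ether 19 into the acetal as in step 1, so the inter-ring ester exists before ring A does and C1, being α to an ester, should not ionise.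

**Step 10**
Reactants: 20 4,4-diethoxy-2-oxobutanoate of the C1 hydroxyl of 17; 7 tert-butyldimethyl({2-[(trimethylsilyl)oxy]prop-2-en-1-yl}oxy)silane
Product: 23 ester of O1 of 17 with (1S,4R,5S)-4-[(tert-butyldimethylsilyl)oxy]-1,5-dihydroxy-3-oxocyclohexane-1-carboxylic acid (ring A configured as in 10), via silyl aldol adduct 21 (not isolated), via keto aldehyde 22 (not isolated)
Conditions: Cu(OTf)2 (20 mol%), (S,S)-t-Bu-box (22 mol%), THF, −78 °C; then H2O, CF3CO2H (0.5 equiv), proline (0.5 equiv, the enantiomer matched to 22), DMSO, 0 °C to rt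
Reagents that add atoms: water (O)
Why: The same one-flask Mukaiyama aldol and Hajos–Parrish-type 6-(enolendo)-exo-trig aldol cyclization as in step 3 should build ring A on the keto ester already bound to O1 of ring B, with C1′ set by si-face attack under the (S,S)-catalyst, which is relied on to override the remote centers of ring B, and C4′ and C5′ set from C1′ through the all-equatorial chair.

**Step 11**
Reactants: 23 ester of O1 of 17 with (1S,4R,5S)-4-[(tert-butyldimethylsilyl)oxy]-1,5-dihydroxy-3-oxocyclohexane-1-carboxylic acid; 16 (2E)-3-(2,2-dimethyl-1,3-benzodioxol-5-yl)prop-2-enoic acid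
Product: 24 the O5′ (2E)-3-(2,2-dimethyl-1,3-benzodioxol-5-yl)prop-2-enoate of 23
Conditions: DCC, DMAP (cat.), CH2Cl2, 0 °C
Reagents that add atoms: none
Why: Steglich esterification should acylate the only secondary hydroxyl of 23, the equatorial O5′, while the C3′ ketone still stands in for O3′ and the tertiary O1′ is unreactive, the low temperature being chosen to avoid β-elimination of the new ester from the β-acyloxy ketone.

**Step 12**
Reactants: 24 the O5′ (2E)-3-(2,2-dimethyl-1,3-benzodioxol-5-yl)prop-2-enoate of 23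
Product: 25 the (3′S) axial alcohol from 24, ring A being (1R,3S,4S,5S) with O1′, O3′ and O4′ cis (the fully protected target)
Conditions: Et2BOMe, THF/MeOH (4:1), −78 °C; then NaBH4, −78 °C; AcOH, MeOH co-evaporation
Reagents that add atoms: none
Why: Narasaka–Prasad reduction as in step 5, in which boron chelation between the axial O1′ and the C3′ carbonyl should direct external hydride to the equatorial face and give the axial C3′ hydroxyl, while borohydride at −78 °C should leave the esters and cinnamoyl double bonds untouched.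

**Step 13**
Reactants: 25 the fully protected target
Product: 26 (1S,3S,4R,5S)-3-{[(2E)-3-(3,4-dihydroxyphenyl)prop-2-enoyl]oxy}-1-{[(1R,3S,4S,5S)-5-{[(2E)-3-(3,4-dihydroxyphenyl)prop-2-enoyl]oxy}-1,3,4-trihydroxycyclohexane-1-carbonyl]oxy}-4,5-dihydroxycyclohexane-1-carboxylic acid
Conditions: CF3CO2H/H2O (9:1), 0 °C to rt; reverse-phase chromatography
Reagents that add atoms: none
Why: Aqueous trifluoroacetic acid should remove every acid-labile group in one operation (acidolysis of the tert-butyl ester, hydrolysis of the three silyl ethers and the two catechol ketals), while the three carboxylic esters and all stereocenters are stable to acid at room temperature.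

**Compound list**

1 | tert-butyl chlorooxoacetate | CC(C)(C)OC(=O)C(=O)Cl | starting material
2 | ethyl vinyl ether | C=COCC | starting material
3 | tert-butyl 4-chloro-4-ethoxy-2-oxobutanoate (racemic) | CCOC(Cl)CC(=O)C(=O)OC(C)(C)C | intermediate
4 | tert-butyl 4,4-diethoxy-2-oxobutanoate | CCOC(CC(=O)C(=O)OC(C)(C)C)OCC | intermediate
5 | 1-[(tert-butyldimethylsilyl)oxy]propan-2-one | CC(=O)CO[Si](C)(C)C(C)(C)C | starting material
6 | lithium 3-[(tert-butyldimethylsilyl)oxy]prop-1-en-2-olate | C=C([O-])CO[Si](C)(C)C(C)(C)C.[Li+] | intermediate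
7 | tert-butyldimethyl({2-[(trimethylsilyl)oxy]prop-2-en-1-yl}oxy)silane | C=C(CO[Si](C)(C)C(C)(C)C)O[Si](C)(C)C | intermediate
8 | tert-butyl (2S)-5-[(tert-butyldimethylsilyl)oxy]-2-(2,2-diethoxyethyl)-4-oxo-2-[(trimethylsilyl)oxy]pentanoate | C[Si](C)(C)O[C@](CC(OCC)OCC)(C(=O)OC(C)(C)C)CC(=O)CO[Si](C)(C)C(C)(C)C | intermediate
9 | tert-butyl (2S)-5-[(tert-butyldimethylsilyl)oxy]-2-hydroxy-4-oxo-2-(2-oxoethyl)pentanoate | O[C@](CC=O)(C(=O)OC(C)(C)C)CC(=O)CO[Si](C)(C)C(C)(C)C | intermediate
10 | tert-butyl (1S,4R,5S)-4-[(tert-butyldimethylsilyl)oxy]-1,5-dihydroxy-3-oxocyclohexane-1-carboxylate (O1 and O4 cis, O5 trans to both) | O[C@]1(C(=O)OC(C)(C)C)CC(=O)[C@H](O[Si](C)(C)C(C)(C)C)[C@@H](O)C1 | intermediate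
11 | tert-butyl (1S,4R,5S)-4,5-bis[(tert-butyldimethylsilyl)oxy]-1-hydroxy-3-oxocyclohexane-1-carboxylate | O[C@]1(C(=O)OC(C)(C)C)CC(=O)[C@H](O[Si](C)(C)C(C)(C)C)[C@@H](O[Si](C)(C)C(C)(C)C)C1 | intermediate
12 | tert-butyl (1R,3S,4S,5S)-4,5-bis[(tert-butyldimethylsilyl)oxy]-1,3-dihydroxycyclohexane-1-carboxylate (O1, O3 and O4 cis) | O[C@]1(C(=O)OC(C)(C)C)C[C@H](O)[C@H](O[Si](C)(C)C(C)(C)C)[C@@H](O[Si](C)(C)C(C)(C)C)C1 | intermediate
13 | 3,4-dihydroxybenzaldehyde | O=Cc1ccc(O)c(O)c1 | starting material
14 | 2,2-dimethyl-1,3-benzodioxole-5-carbaldehyde | O=Cc1ccc2OC(C)(C)Oc2c1 | intermediate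
15 | 2-[(2,2-dimethyl-1,3-benzodioxol-5-yl)methylidene]propanedioic acid | OC(=O)C(=Cc1ccc2OC(C)(C)Oc2c1)C(=O)O | intermediate
16 | (2E)-3-(2,2-dimethyl-1,3-benzodioxol-5-yl)prop-2-enoic acid | OC(=O)/C=C/c1ccc2OC(C)(C)Oc2c1 | intermediate
17 | tert-butyl (1R,3S,4S,5S)-4,5-bis[(tert-butyldimethylsilyl)oxy]-3-{[(2E)-3-(2,2-dimethyl-1,3-benzodioxol-5-yl)prop-2-enoyl]oxy}-1-hydroxycyclohexane-1-carboxylate | O[C@]1(C(=O)OC(C)(C)C)C[C@H](OC(=O)/C=C/c2ccc3OC(C)(C)Oc3c2)[C@H](O[Si](C)(C)C(C)(C)C)[C@@H](O[Si](C)(C)C(C)(C)C)C1 | intermediate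
18 | chlorooxoacetate of the C1 hydroxyl of 17 | O=C(Cl)C(=O)O[C@]1(C(=O)OC(C)(C)C)C[C@H](OC(=O)/C=C/c2ccc3OC(C)(C)Oc3c2)[C@H](O[Si](C)(C)C(C)(C)C)[C@@H](O[Si](C)(C)C(C)(C)C)C1 | intermediate
19 | 4-chloro-4-ethoxy-2-oxobutanoate of the C1 hydroxyl of 17 (both epimers at the chloro ether carbon) | CCOC(Cl)CC(=O)C(=O)O[C@]1(C(=O)OC(C)(C)C)C[C@H](OC(=O)/C=C/c2ccc3OC(C)(C)Oc3c2)[C@H](O[Si](C)(C)C(C)(C)C)[C@@H](O[Si](C)(C)C(C)(C)C)C1 | intermediate
20 | 4,4-diethoxy-2-oxobutanoate of the C1 hydroxyl of 17 | CCOC(CC(=O)C(=O)O[C@]1(C(=O)OC(C)(C)C)C[C@H](OC(=O)/C=C/c2ccc3OC(C)(C)Oc3c2)[C@H](O[Si](C)(C)C(C)(C)C)[C@@H](O[Si](C)(C)C(C)(C)C)C1)OCC | intermediate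
21 | ester of O1 of 17 with (2S)-5-[(tert-butyldimethylsilyl)oxy]-2-(2,2-diethoxyethyl)-4-oxo-2-[(trimethylsilyl)oxy]pentanoic acid | C[Si](C)(C)O[C@](CC(OCC)OCC)(C(=O)O[C@]1(C(=O)OC(C)(C)C)C[C@H](OC(=O)/C=C/c2ccc3OC(C)(C)Oc3c2)[C@H](O[Si](C)(C)C(C)(C)C)[C@@H](O[Si](C)(C)C(C)(C)C)C1)CC(=O)CO[Si](C)(C)C(C)(C)C | intermediate
22 | ester of O1 of 17 with (2S)-5-[(tert-butyldimethylsilyl)oxy]-2-hydroxy-4-oxo-2-(2-oxoethyl)pentanoic acid | O[C@](CC=O)(C(=O)O[C@]1(C(=O)OC(C)(C)C)C[C@H](OC(=O)/C=C/c2ccc3OC(C)(C)Oc3c2)[C@H](O[Si](C)(C)C(C)(C)C)[C@@H](O[Si](C)(C)C(C)(C)C)C1)CC(=O)CO[Si](C)(C)C(C)(C)C | intermediate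
23 | ester of O1 of 17 with (1S,4R,5S)-4-[(tert-butyldimethylsilyl)oxy]-1,5-dihydroxy-3-oxocyclohexane-1-carboxylic acid (ring A configured as in 10) | O[C@]1(C(=O)O[C@]2(C(=O)OC(C)(C)C)C[C@H](OC(=O)/C=C/c3ccc4OC(C)(C)Oc4c3)[C@H](O[Si](C)(C)C(C)(C)C)[C@@H](O[Si](C)(C)C(C)(C)C)C2)CC(=O)[C@H](O[Si](C)(C)C(C)(C)C)[C@@H](O)C1 | intermediate
24 | 23 acylated at O5′ with the acyl group of 16 (ring A (1S,4R,5S), still the 3′-ketone) | O[C@]1(C(=O)O[C@]2(C(=O)OC(C)(C)C)C[C@H](OC(=O)/C=C/c3ccc4OC(C)(C)Oc4c3)[C@H](O[Si](C)(C)C(C)(C)C)[C@@H](O[Si](C)(C)C(C)(C)C)C2)CC(=O)[C@H](O[Si](C)(C)C(C)(C)C)[C@@H](OC(=O)/C=C/c3ccc4OC(C)(C)Oc4c3)C1 | intermediate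
25 | 24 with the C3′ ketone reduced to the axial alcohol (ring A (1R,3S,4S,5S); fully protected target) | O[C@]1(C(=O)O[C@]2(C(=O)OC(C)(C)C)C[C@H](OC(=O)/C=C/c3ccc4OC(C)(C)Oc4c3)[C@H](O[Si](C)(C)C(C)(C)C)[C@@H](O[Si](C)(C)C(C)(C)C)C2)C[C@H](O)[C@H](O[Si](C)(C)C(C)(C)C)[C@@H](OC(=O)/C=C/c3ccc4OC(C)(C)Oc4c3)C1 | intermediate
26 | (1S,3S,4R,5S)-3-{[(2E)-3-(3,4-dihydroxyphenyl)prop-2-enoyl]oxy}-1-{[(1R,3S,4S,5S)-5-{[(2E)-3-(3,4-dihydroxyphenyl)prop-2-enoyl]oxy}-1,3,4-trihydroxycyclohexane-1-carbonyl]oxy}-4,5-dihydroxycyclohexane-1-carboxylic acid | O[C@]1(C(=O)O[C@]2(C(=O)O)C[C@H](OC(=O)/C=C/c3ccc(O)c(O)c3)[C@H](O)[C@@H](O)C2)C[C@H](O)[C@H](O)[C@@H](OC(=O)/C=C/c3ccc(O)c(O)c3)C1 | target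

**Totals**

Total step count: 13. Longest linear sequence: 10 steps (steps 1, 3, 4, 5, 8, 9, 10, 11, 12, 13).

**Steps most likely to fail**

Step 10. The Lewis acid may be held by the many donor oxygens of 20 or may ionise its acetal, and the chiral ester may oppose the catalyst, so that C1′ forms with poor facial selectivity. The fallback sets out from 20 and 5 and replaces Lewis acid activation by a pre-formed boron enolate. Ketone 5 with chlorodicyclohexylborane and Et3N (Et2O, −78 °C) should give the terminal dicyclohexylboron enolate F6, which adds to the keto group of 20 without external activation. Work-up should give the tertiary alcohol acetal F7, whose two C1′ epimers are diastereomers and separable by chromatography. Treatment of F7 with aqueous CF3CO2H and proline, as in the second stage of step 10, then rejoins the route at 22 and hence 23.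

Step 3. The β-keto acetal may lose ethanol under the Lewis acid before the aldol takes place, and a ring closure that shares the flask with the first aldol may run with poor facial selectivity or with retro-aldol erosion at C1. The fallback sets out from 7 and carries the latent aldehyde as a terminal alkene. tert-Butyl 2-oxopent-4-enoate F1 (from di-tert-butyl oxalate and allylmagnesium bromide, THF, −78 °C) undergoes the same copper-catalysed Mukaiyama aldol with 7 to give the silyl ether F2. Acidic work-up gives the tertiary alcohol F3, and ozonolysis (O3, CH2Cl2, −78 °C; PPh3) gives keto aldehyde 9 as an isolated compound, where the route is rejoined. The ring closure to 10 is then run as a separate step, in which amine catalyst, solvent and equilibration time can be chosen without regard to the first aldol.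

Step 9. Acylation of the hindered tertiary hydroxyl, which has a syn-axial neighbour, may be slow, and the long exposure to acyl chloride and vinyl ether on the substrate may cost silyl ether or ketal groups. The fallback sets out from 17 and makes the carbon–carbon bond of the side chain first on a small molecule. Ethyl vinyl ether 2 and oxalyl chloride give (E)-4-ethoxy-2-oxobut-3-enoyl chloride F4, which acylates 17 in a single event (pyridine, DMAP, CH2Cl2, 0 °C) to the vinylogous ester F5. Acid-catalysed addition of ethanol (EtOH, pyridinium p-toluenesulfonate, rt) returns to the route at 20.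

**Further compounds**

F1 | step 3 | tert-butyl 2-oxopent-4-enoate | C=CCC(=O)C(=O)OC(C)(C)C
F2 | step 3 | tert-butyl (2S)-5-[(tert-butyldimethylsilyl)oxy]-4-oxo-2-(prop-2-en-1-yl)-2-[(trimethylsilyl)oxy]pentanoate | C[Si](C)(C)O[C@](CC=C)(C(=O)OC(C)(C)C)CC(=O)CO[Si](C)(C)C(C)(C)C
F3 | step 3 | tert-butyl (2S)-5-[(tert-butyldimethylsilyl)oxy]-2-hydroxy-4-oxo-2-(prop-2-en-1-yl)pentanoate | O[C@](CC=C)(C(=O)OC(C)(C)C)CC(=O)CO[Si](C)(C)C(C)(C)C
F4 | step 9 | (E)-4-ethoxy-2-oxobut-3-enoyl chloride | CCO/C=C/C(=O)C(=O)Cl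
F5 | step 9 | (E)-4-ethoxy-2-oxobut-3-enoate of the C1 hydroxyl of 17 | CCO/C=C/C(=O)C(=O)O[C@]1(C(=O)OC(C)(C)C)C[C@H](OC(=O)/C=C/c2ccc3OC(C)(C)Oc3c2)[C@H](O[Si](C)(C)C(C)(C)C)[C@@H](O[Si](C)(C)C(C)(C)C)C1
F6 | step 10 | tert-butyl({2-[(dicyclohexylboranyl)oxy]prop-2-en-1-yl}oxy)dimethylsilane | C=C(CO[Si](C)(C)C(C)(C)C)OB(C1CCCCC1)C1CCCCC1
F7 | step 10 | ester of O1 of 17 with (2S)-5-[(tert-butyldimethylsilyl)oxy]-2-(2,2-diethoxyethyl)-2-hydroxy-4-oxopentanoic acid | O[C@](CC(OCC)OCC)(C(=O)O[C@]1(C(=O)OC(C)(C)C)C[C@H](OC(=O)/C=C/c2ccc3OC(C)(C)Oc3c2)[C@H](O[Si](C)(C)C(C)(C)C)[C@@H](O[Si](C)(C)C(C)(C)C)C1)CC(=O)CO[Si](C)(C)C(C)(C)C
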